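The numbers in the tables were computed for an exercise, and the scatter is random.

Leave the reagent of the west flask at 0.600 M, equal to its starting material, and let time do the work. Here is the case for that.

the same everywhere: starting material 0.600 M; free catalyst 0.0180 M

|  | reagent | time |
|---|---|---|
| north-east | 0.600 M |  |
| north | 1.80 M |  |
| west | 0.600 M | 27 h |

- north-east run (time / h: [product] / M): 0.24: 0.006; 0.74: 0.049; 1.4: 0.093; 2.2: 0.156; 3.2: 0.206; 4.3: 0.256; 5.5: 0.295; 6.8: 0.340
- north run (time / h: [product] / M): 0.24: 0.042; 0.74: 0.120; 1.4: 0.216; 2.2: 0.317; 3.2: 0.417; 4.3: 0.490; 5.5: 0.528; 6.8: 0.560

(readings scatter by 0.006 M)

- Overall: starting material + reagent -> product, with free catalyst as catalyst.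
- Constant volume, constant temperature.
- "The second partner" is reagent.
- An order is taken over about fifteen percent of the charge, up and down.

* apparent order in [reagent] of the starting rate, round the charge of the north-east run (the rate where two percent of its starting material have turned into product)
* product in the west run at 27 h, as a share of the starting material charged

Compare the two flasks while each has made about the same small amount of product. The north-east flask rose from 0.049 M to 0.093 M between 0.74 h and 1.4 h, a slope of 0.0667 M h⁻¹. The north flask rose from 0.042 M to 0.120 M between 0.24 h and 0.74 h, a slope of 0.156 M h⁻¹. So 3.00 times the reagent buys 2.34 times the rate, less than the charge ratio.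

From these readings I take 0.774 as n, the two-point reagent order: the logarithm of the rate ratio over the logarithm of the reagent ratio. It is an apparent order and it spans the whole step up in reagent, but it is my estimate round the north-east charge. Each slope rests on two scattered readings, so n is a reading too.

So the north charge spends 1.20 M of extra reagent for that gain in rate. Time looks cheaper. The north-east flask had turned 56.7% of its starting material into product by 6.8 h, and the west flask, with the same charge, gets 3.97 such spans. If each span turns the same share of what remains, I expect 96.4% in the west flask.

The forecast gives 0.84 and 96%, reasoning that “This suggests substrate partly saturates the catalyst”. Its order stands above mine, and its west value stands just below mine.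

    free catalyst + starting material → loaded catalyst + by-product (5.400 L mol⁻¹ h⁻¹)
    loaded catalyst + reagent → product + free catalyst (9.648 L mol⁻¹ h⁻¹)
    starting material + reagent + product → 2 product (0.3208 L² mol⁻² h⁻¹)
    starting material + reagent → product (0.1073 L mol⁻¹ h⁻¹)

Round the north-east charge the apparent order is 0.72, below my n of 0.774 and the forecast's 0.84, and the west flask gives 92.6%, below my 96.4%. The north-east flask took 2.28 h to turn a quarter of its charge into product; n turns that into 0.973 h for the north flask, which took 0.946 h. In the west flask, free catalyst took up starting material from the start and loaded catalyst passed it on to reagent, while the uncatalysed step ran beside this cycle. As product built up, the step that uses product joined them, and at 27 h the west flask held 0.555 M of product.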